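Take a percent of the solid substrate charged as your unit of account and follow it through the flask. It dissolves, becomes starting material, then intermediate, and leaves the intermediate by one of two exits, product or decomposed reagent.

| flask | solid substrate | remark | time |
|---|---|---|---|
| noon | 0.10 mM | run made earlier |  |
| spring | 0.40 mM | run made earlier |  |
| flask | 0.20 mM |  | 8.0 min |

| run | time / min | product / % | starting material / % | solid substrate / % |
|---|---|---|---|---|
| noon | 0.833 | 13.5 | 30.6 | 1.0 |
| noon | 2.50 | 62.0 | 1.6 | 0 |
| noon | 4.00 | 77.3 | 0 | 0 |
| noon | 6.00 | 83.0 | 0 | 0 |
| noon | 10.0 | 86.1 | 0 | 0.3 |
| spring | 0.833 | 3.0 | 17.4 | 61.4 |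
| spring | 1.33 | 10.2 | 19.6 | 42.8 |
| spring | 2.50 | 35.4 | 16.7 | 0 |
| spring | 5.00 | 78.1 | 0.2 | 0 |
| spring | 10.0 | 84.9 | 0 | 0 |

(standard deviation of a reading: 1 percentage point)

* amount of product at 8.0 min, in percent of the solid substrate charged
* concentration of starting material in solution at 8.0 min, in percent of saturation

- as a solid, counted per litre of solution: solid substrate
- candidate steps: starting material -> intermediate; intermediate -> product; solid substrate <-> starting material; intermediate -> decomposed reagent
- at the start none of the solid substrate is in solution
- starting material means what is dissolved; the solid is not counted in it

The last entries nearly agree: product reads 86.1% in the noon run and 84.9% in the spring run, though 0.10 mM and 0.40 mM were charged. Read with their scatter, their mean is the product share, the part of each unit that takes the product exit, the selectivity of this branch: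

product share = 85.5%

The gap, share minus product, is what has yet to reach that exit. In the noon run it falls from 23 percentage points at 2.50 min to 8.2 points at 4.00 min, so:

clearing constant = 0.702 min⁻¹

The spring gap at 5.00 min is 7.4 points. Shrunk at this rate up to 8.0 min, it leaves:

gap = 0.9 points, product = 84.6%

That is this reckoning's figure for the flask, charged with 0.20 mM. The forecast stands higher, at 85.2% of product and <0.001% of saturation, holding that “the yield is concentration independent”.

The flask gives 85.5% of product and 0% of saturation.

    starting material → intermediate (k = 0.0350 s⁻¹)
    intermediate → product (k = 0.0110 s⁻¹)
    solid substrate ⇌ starting material, rate k3*(cs3 - [starting material]) while solid is left; crystals form when [starting material] > cs3 (solubility = 0.190 mM, k = 0.0210 s⁻¹)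
    intermediate → decomposed reagent (k = 0.00180 s⁻¹)

The second exit is the main reason the share stands short of the whole: without the step from intermediate to decomposed reagent, this flask gives 98.9% of product instead of 85.5%. The low solubility of starting material makes no difference to this flask's product. With 0.531% still intermediate in this flask at 8.0 min, the share gives 85.0%, against the 85.5% the flask gives. The neighbour flask, stopped at 3.0 min, holds 23.5% of intermediate and 0.735% of dissolved starting material, so the share gives 64.8%, and that flask gives 65.1%.

The numbers in the tables come from a simulation from invented constants; the scatter is artificial.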